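Start from the leftover in the larch run: at 90.0 s, 57.0% of the starting material has not become product, so ask first how much of that leftover can still convert, then how fast. These are the flasks, the readings and the questions:

the same everywhere: free catalyst 25 µM
- larch: starting material 5 mM; reagent 5.25 mM; protic impurity 1 mM; run made earlier
- maple: starting material 2.5 mM; reagent 5.25 mM; protic impurity 1 mM; run made earlier
- ash: starting material 10 mM; reagent 5.25 mM; protic impurity 1 mM; run made earlier
- north-east: starting material 5.0 mM; reagent 5.25 mM (fed, over 1.5 min); protic impurity 1.00 mM; all else is in the flask from the start; the feed brings no volume worth counting; time 2.5 min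
- west: starting material 5.0 mM (fed, over 1.5 min); reagent 5.25 mM; protic impurity 1.00 mM; all else is in the flask from the start; the feed brings no volume worth counting; time 2.5 min
- north-west: starting material 5.0 mM; reagent 5.25 mM; protic impurity 1.00 mM; everything together at the start; time 2.5 min
- south-west: starting material 5.0 mM (in portions, 2, over 1.5 min); reagent 5.25 mM; protic impurity 1.00 mM; first portion at the start, last at 1.5 min; time 2.5 min

larch run (percent of the starting material charged)

| time / s | product / % |
|---|---|
| 10.0 | 6 |
| 12.0 | 6 |
| 15.0 | 10 |
| 25.0 | 12 |
| 40.0 | 20 |
| 60.0 | 30 |
| 90.0 | 43 |

maple run (percent of the starting material charged)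

| time / min | product / % |
|---|---|
| 0.250 | 12 |
| 0.333 | 19 |
| 0.500 | 26 |
| 0.833 | 38 |
| 1.33 | 53 |
| 2.00 | 65 |
| 3.00 | 76 |

ash run (percent of the starting material charged)

| time / min | product / % |
|---|---|
| 0.417 | 7 |
| 0.833 | 16 |
| 1.33 | 22 |
| 1.50 | 22 |
| 2.00 | 30 |
| 2.50 | 37 |
| 3.00 | 41 |

(scatter of a reading: 1.5 percentage points)

* the flask with the highest amount of product, in percent of the starting material charged ("all alike" if they lie within 1.5 percentage points) (north-east / west / north-west / south-west / all alike)
* final product, as a percentage of the starting material charged, in north-east
* final product, as a percentage of the starting material charged, in west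
* final product, as a percentage of the starting material charged, in north-west
* final product, as a percentage of the starting material charged, in south-west



Take the end state first. With 1.05 equivalents of reagent, the starting material is the limiting reagent and the ceiling looks like full conversion. But suppose the protic impurity takes reagent one for one, and a lower ceiling follows:

Y = (c(reagent) − c(protic impurity)) / c(starting material) = 85.0%

The ash run doesn't refuse this: at its last reading it holds 4.10 mM of product, less than the 4.25 mM that this ceiling allows, so keep Y as the cautious height.

Now try the pace. The larch run has the charges of north-west, so extend its line of 1.43 mM min⁻¹ to 2.5 min, which gives north-west 71.7% as a first estimate. Yet maple, late in its run, gains 0.275 mM min⁻¹, less than that line, so drop the line and let product close its distance to Y at a steady fraction per minute, pseudo-first-order in form. Call this the larch clock, the rate constant of the approach to Y, read from the last larch reading: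

k = ln(Y / (Y − y)) / t = 0.470 min⁻¹

y(t) = Y − Y·exp(−k·t)

Give each part of a charge its own clock, starting when it enters, and average:

north-west: 58.7%
south-west: 45.3%
west: 46.9%

Doubt the separate clocks, though: ash, with twice the larch charge of starting material, gains 1.92 mM min⁻¹ early, a factor of 1.34 on the larch pace, so hold the fed figures loosely. The clock puts north-west above these two and says nothing of north-east, where the reagent is fed.

The forecast gives 61% for north-west, differing from my figure, with 52% for north-east, 50% for south-west and 49% for west, and names north-west: “Starting everything together should win.”

The flasks give north-west 59.0%, north-east 51.0%, south-west 44.8% and west 39.3%, so north-west stands highest.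

    reagent + free catalyst → catalyst intermediate A (k = 734 M⁻¹ s⁻¹)
    2 catalyst intermediate A → spent catalyst (k = 621 M⁻¹ s⁻¹)
    catalyst intermediate D → free catalyst + product (k = 5.66 s⁻¹)
    catalyst intermediate B → released group + catalyst intermediate C (k = 8.10 s⁻¹)
    catalyst intermediate C → catalyst intermediate D (k = 7.32 s⁻¹)
    starting material + catalyst intermediate A ⇌ catalyst intermediate B (K = 440 M⁻¹, k = 1720 M⁻¹ s⁻¹)
    starting material + protic impurity → quenched substrate (k = 1.64 M⁻¹ s⁻¹)

The clock's 58.7% stands against 59.0% in north-west, but it overshoots west by 7.6 percentage points. At 2.50 min in north-west, the forward binding of starting material took catalyst intermediate A 320 times as fast as pairing into spent catalyst did, yet spent catalyst holds 25.9% of the catalyst charged there, and at the same time in west it holds more, 43.1%. The scheme has the protic impurity take starting material, not reagent, so treat Y as an assumed height. For north-west left until 4.0 min, the clock gives 72.0%; the computed flask gives 73.8%.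

(The earlier runs and the new flask are simulated for substances that don't exist; noise was put on by code.)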